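**Plan**
Retrosynthesis: the 4'-O-pivalate and the methyl groups on O5 and O8 come off first. Then O1–C8a is cut, which opens ring C to a 2-methoxy-1,3-diketone. After that C2–C3 (enolate aroylation), C4–C4a (aryllithium plus Weinreb amide) and O7–prenyl are cut.
Enabling feature: in ring A the oxygens on C5 and C8 are para to each other, and O1 sits on C8a beside the acyl-bearing C4a. Ring A is therefore the reduced form of a 2-acyl-1,4-benzoquinone that has taken up an oxygen nucleophile at its most electrophilic carbon.
Forward: rings A and B are bought as benzenes. The three-carbon bridge is attached at C4a–C4 and then at C3–C2, and ring C closes last, in the anodic step.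
Stereochemistry: none has to be set. The central carbon of the diketone is configurationally labile and becomes sp2 on ring closure.

Key step: step 7

Remark: the target has no stereocentre and no E/Z element, so the compound drawn is its only stereoisomer and no asymmetric step is needed.
Remark: 4-bromo-2,5-dimethoxybenzaldehyde and N,2-dimethoxy-N-methylacetamide are taken as catalogue chemicals.

**Route**

Step 1
Reactants: 1 4-bromo-2,5-dimethoxybenzaldehyde
Product: 3 4-bromo-2,5-dimethoxyphenol, via aryl formate 2 (not isolated)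
Conditions: mCPBA, CH2Cl2, 0 °C→rt; NaHCO3 wash; then K2CO3 (cat.), MeOH, rt
Reagents that add atoms: mCPBA, OOC(=O)c1cccc(Cl)c1
Why: Baeyer–Villiger oxidation of an electron-rich benzaldehyde (the peracid form of the Dakin reaction): the ortho-methoxyaryl group migrates in preference to hydride, the formate is lost by methanolysis, and the bromine already marks the carbon para to the new phenol that will carry the side chain.

Step 2
Reactants: 3 4-bromo-2,5-dimethoxyphenol; 4 prenyl bromide
Product: 5 1-bromo-2,5-dimethoxy-4-(3-methylbut-2-enyloxy)benzene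
Conditions: K2CO3, acetone, reflux
Reagents that add atoms: none
Why: Williamson ether synthesis: the phenoxide displaces the primary allylic bromide by SN2 at oxygen, and the aryl bromide is inert to carbonate.

Step 3
Reactants: 5 1-bromo-2,5-dimethoxy-4-(3-methylbut-2-enyloxy)benzene; 6 N,2-dimethoxy-N-methylacetamide
Product: 8 1-[2,5-dimethoxy-4-(3-methylbut-2-enyloxy)phenyl]-2-methoxyethanone, via aryllithium 7 (not isolated)
Conditions: n-BuLi (1.05 equiv), THF, −78 °C; then 6, −78→0 °C; aq NH4Cl
Reagents that add atoms: none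
Why: Bromine–lithium exchange followed by the Weinreb ketone synthesis: exchange at −78 °C outruns deprotonation of the prenyl ether, the acyl group enters only at the formerly brominated carbon (future C4a), and the N-methoxyamide prevents a second addition.

Step 4
Reactants: 9 vanillic acid
Product: 10 3-methoxy-4-pivaloyloxybenzoic acid
Conditions: PivCl (1.1 equiv), NaOH (2.2 equiv), H2O–THF, 0 °C; then HCl to pH 2
Reagents that add atoms: pivaloyl chloride, CC(C)(C)C(=O)Cl
Why: Schotten–Baumann acylation: the phenoxide is acylated, any mixed anhydride at the carboxylate is hydrolysed in the aqueous base, and the hindered aryl pivalate survives the cold alkaline medium.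

Step 5
Reactants: 10 3-methoxy-4-pivaloyloxybenzoic acid
Product: 11 3-methoxy-4-pivaloyloxybenzoyl chloride
Conditions: (COCl)2, DMF (cat.), CH2Cl2, 0 °C→rt
Reagents that add atoms: oxalyl chloride, ClC(=O)C(=O)Cl
Why: Acid chloride formation under Vilsmeier-type DMF catalysis runs at room temperature without touching the aryl ester or the methyl ether.

Step 6
Reactants: 8 1-[2,5-dimethoxy-4-(3-methylbut-2-enyloxy)phenyl]-2-methoxyethanone; 11 3-methoxy-4-pivaloyloxybenzoyl chloride
Product: 13 1-[2,5-dimethoxy-4-(3-methylbut-2-enyloxy)phenyl]-2-methoxy-3-(3-methoxy-4-pivaloyloxyphenyl)propane-1,3-dione, via lithium enolate 12 (not isolated)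
Conditions: LiHMDS (2.2 equiv), THF, −78 °C; then 11 (1.0 equiv), −78→−20 °C; AcOH quench
Reagents that add atoms: none
Why: Claisen-type C-acylation of a preformed lithium enolate by an aroyl chloride: the α-methoxy group chelates lithium and favours attack through carbon, the second equivalent of base absorbs the acidic proton of 13, the hindered pivalate is not attacked at low temperature, and the new central carbon is a racemic, labile centre that disappears in step 7.

Step 7
Reactants: 13 1-[2,5-dimethoxy-4-(3-methylbut-2-enyloxy)phenyl]-2-methoxy-3-(3-methoxy-4-pivaloyloxyphenyl)propane-1,3-dione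
Product: 16 5,8-dihydroxy-3-methoxy-2-(3-methoxy-4-pivaloyloxyphenyl)-7-(3-methylbut-2-enyloxy)chromen-4-one, via acylquinone 14 (not isolated), via flavone-5,8-quinone 15 (not isolated)
Conditions: RVC anode, Pt cathode, divided cell (Nafion), potential held at the first anodic wave of 13 (expected near +1.3 V against Ag/AgCl), 4 F/mol, LiClO4 (0.1 M), AcOH/NaOAc buffer (pH ≈ 5), MeCN–H2O 4:1, 0 °C→rt, Ar; then aq Na2S2O4, EtOAc
Reagents that add atoms: water, O
Why: Proposed new method: two-electron anodic oxidation of the 1,2,4-trialkoxyarene of 13, with ipso capture by water at the two para-related methoxy-bearing carbons, expels both methoxy groups as methanol and leaves acylquinone 14, in which the carbon that becomes C8a is β both to the ring carbonyl (future C5) and to the side-chain ketone (future C4). The buffer enolises the diketone and the enol oxygen of the aroyl carbonyl adds to that carbon in a 6-endo-trig oxa-Michael closure that forms O1–C8a and ring C, attack through C3 being excluded because it would need a four-membered ring, and tautomerisation then gives 16. Because 16 is oxidised more easily than 13 and would also be oxidised by unreacted 14, the charge is set at 4 F/mol so that all material converges on flavone quinone 15, which dithionite returns to 16 in the work-up. The closest known reaction types are anodic or cerium(IV) oxidative demethylation of 1,4-dimethoxyarenes to quinones and the addition of alcohols and phenols to C3 of 2-acyl-1,4-benzoquinones, whereas their combination with an enol oxygen as the nucleophile has not been shown. No stereocentre is formed. The step needs oxidation at ring A only, which is secured by holding the potential at the wave of the trialkoxyarene, well below what is expected for the prenyl alkene and for the acylated, pivaloylated ring B, and by a weakly acidic buffer that keeps the diketone out of its easily oxidised enolate form and spares the prenyl ether.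

Step 8
Reactants: 16 5,8-dihydroxy-3-methoxy-2-(3-methoxy-4-pivaloyloxyphenyl)-7-(3-methylbut-2-enyloxy)chromen-4-one
Product: 17 3,5,8-trimethoxy-2-(3-methoxy-4-pivaloyloxyphenyl)-7-(3-methylbut-2-enyloxy)chromen-4-one
Conditions: MeI (excess), K2CO3, DMF, Ar, rt→45 °C
Reagents that add atoms: iodomethane, CI
Why: Williamson O-methylation of both phenols: O8 reacts readily and the chelated O5 follows with excess iodomethane on gentle warming, exclusion of air keeps the hydroquinone from re-oxidising, and anhydrous carbonate leaves the pivalate in place so that O4' stays masked.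

Step 9
Reactants: 17 3,5,8-trimethoxy-2-(3-methoxy-4-pivaloyloxyphenyl)-7-(3-methylbut-2-enyloxy)chromen-4-one
Product: 18 4'-hydroxy-3,5,8,3'-tetramethoxy-7-prenyloxyflavone
Conditions: K2CO3 (1.5 equiv), MeOH–THF, rt; AcOH quench
Reagents that add atoms: none
Why: Base-mediated transesterification of the aryl ester with methanol frees the 4'-phenol, while the methyl and prenyl ethers and the 3-methoxychromone ring are stable to methanolic carbonate at room temperature.

**Compound list**
1 | 4-bromo-2,5-dimethoxybenzaldehyde | COc1cc(Br)c(OC)cc1C=O | starting material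
2 | 4-bromo-2,5-dimethoxyphenyl formate | COc1cc(Br)c(OC)cc1OC=O | intermediate
3 | 4-bromo-2,5-dimethoxyphenol | COc1cc(Br)c(OC)cc1O | intermediate
4 | prenyl bromide (1-bromo-3-methylbut-2-ene) | CC(C)=CCBr | starting material
5 | 1-bromo-2,5-dimethoxy-4-(3-methylbut-2-enyloxy)benzene | COc1cc(OCC=C(C)C)c(OC)cc1Br | intermediate
6 | N,2-dimethoxy-N-methylacetamide | COCC(=O)N(C)OC | starting material
7 | [2,5-dimethoxy-4-(3-methylbut-2-enyloxy)phenyl]lithium | [Li]c1cc(OC)c(OCC=C(C)C)cc1OC | intermediate
8 | 1-[2,5-dimethoxy-4-(3-methylbut-2-enyloxy)phenyl]-2-methoxyethanone | COCC(=O)c1cc(OC)c(OCC=C(C)C)cc1OC | intermediate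
9 | vanillic acid (4-hydroxy-3-methoxybenzoic acid) | COc1cc(C(=O)O)ccc1O | starting material
10 | 3-methoxy-4-pivaloyloxybenzoic acid | COc1cc(C(=O)O)ccc1OC(=O)C(C)(C)C | intermediate
11 | 3-methoxy-4-pivaloyloxybenzoyl chloride | COc1cc(C(=O)Cl)ccc1OC(=O)C(C)(C)C | intermediate
12 | lithium (Z)-enolate of 8, lithium chelated by the α-methoxy group | [Li]O/C(=C\OC)c1cc(OC)c(OCC=C(C)C)cc1OC | intermediate
13 | 1-[2,5-dimethoxy-4-(3-methylbut-2-enyloxy)phenyl]-2-methoxy-3-(3-methoxy-4-pivaloyloxyphenyl)propane-1,3-dione (racemic, central carbon labile) | COc1cc(C(=O)C(OC)C(=O)c2ccc(OC(=O)C(C)(C)C)c(OC)c2)c(OC)cc1OCC=C(C)C | intermediate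
14 | 2-[2-methoxy-3-(3-methoxy-4-pivaloyloxyphenyl)-3-oxopropanoyl]-5-(3-methylbut-2-enyloxy)-1,4-benzoquinone | O=C1C=C(OCC=C(C)C)C(=O)C=C1C(=O)C(OC)C(=O)c1ccc(OC(=O)C(C)(C)C)c(OC)c1 | intermediate
15 | 3-methoxy-2-(3-methoxy-4-pivaloyloxyphenyl)-7-(3-methylbut-2-enyloxy)chromene-4,5,8-trione | COc1cc(C2=C(OC)C(=O)C3=C(O2)C(=O)C(OCC=C(C)C)=CC3=O)ccc1OC(=O)C(C)(C)C | intermediate
16 | 5,8-dihydroxy-3-methoxy-2-(3-methoxy-4-pivaloyloxyphenyl)-7-(3-methylbut-2-enyloxy)chromen-4-one | COc1cc(-c2oc3c(O)c(OCC=C(C)C)cc(O)c3c(=O)c2OC)ccc1OC(=O)C(C)(C)C | intermediate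
17 | 3,5,8-trimethoxy-2-(3-methoxy-4-pivaloyloxyphenyl)-7-(3-methylbut-2-enyloxy)chromen-4-one | COc1cc(-c2oc3c(OC)c(OCC=C(C)C)cc(OC)c3c(=O)c2OC)ccc1OC(=O)C(C)(C)C | intermediate
18 | 4'-hydroxy-3,5,8,3'-tetramethoxy-7-prenyloxyflavone | COc1cc(-c2oc3c(OC)c(OCC=C(C)C)cc(OC)c3c(=O)c2OC)ccc1O | target

Total step count: 9
Longest linear sequence: 7 (steps 1, 2, 3, 6, 7, 8, 9)

**Steps most likely to fail**

Step 7. Several processes could divert the cascade:
- loss of the prenyl group from the arene radical cation;
- capture of the radical cation by the enol oxygen at the methoxy-bearing ortho carbon in place of water;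
- oxidation at the central carbon of the diketone;
- enolisation too slow to compete with attack of solvent on the quinone.

The fallback uses known chemistry only. Ring A is bought with the C8a oxygen already in place, and the C8 oxygen is added by an Elbs oxidation. It sets out from 10 and 11 and comes back to the route at 18. Acid 10 and chloride 11 are joined (pyridine, CH2Cl2) to 3-methoxy-4-pivaloyloxybenzoic anhydride F1. Allan–Robinson condensation of this anhydride with purchased 2-methoxy-1-(2,4,6-trihydroxyphenyl)ethanone F2 (Et3N, 160 °C), followed by saponification of all ester groups with KOH/MeOH, should give 5,7-dihydroxy-2-(4-hydroxy-3-methoxyphenyl)-3-methoxychromen-4-one F3. Two equivalents of BnBr with K2CO3 alkylate O7 and O4' and leave the chelated 5-OH, giving 7-benzyloxy-2-(4-benzyloxy-3-methoxyphenyl)-5-hydroxy-3-methoxychromen-4-one F4. Elbs persulfate oxidation (K2S2O8, aq KOH, pyridine) places a sulfate para to the 5-OH, giving potassium 7-benzyloxy-2-(4-benzyloxy-3-methoxyphenyl)-5-hydroxy-3-methoxy-4-oxochromen-8-yl sulfate F5. Warm dilute HCl hydrolyses it to 7-benzyloxy-2-(4-benzyloxy-3-methoxyphenyl)-5,8-dihydroxy-3-methoxychromen-4-one F6. MeI/K2CO3 gives 7-benzyloxy-2-(4-benzyloxy-3-methoxyphenyl)-3,5,8-trimethoxychromen-4-one F7. Hydrogenolysis (H2, Pd/C) gives 7-hydroxy-2-(4-hydroxy-3-methoxyphenyl)-3,5,8-trimethoxychromen-4-one F8. One equivalent each of 4 and K2CO3 then alkylates the more acidic 7-OH, a vinylogous acid, to give 18.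

Step 6. O-acylation of the enolate in place of C-acylation, a second acylation of the product, or acyl transfer from the aryl pivalate could erode the coupling. The fallback replaces the acylation by an aldol addition and an oxidation. It sets out from 8 and 11 and comes back at 13. Chloride 11 is reduced with LiAlH(Ot-Bu)3 (THF, −78 °C) to 4-formyl-2-methoxyphenyl pivalate F9. Enolate 12, made from 8 as before, adds to this aldehyde to give 1-[2,5-dimethoxy-4-(3-methylbut-2-enyloxy)phenyl]-3-hydroxy-2-methoxy-3-(3-methoxy-4-pivaloyloxyphenyl)propan-1-one F10. This forms as a mixture of racemic diastereomers, which is of no consequence. Dess–Martin oxidation of the carbinol gives 13.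

Step 8. Aerial re-oxidation of the hydroquinone under base, incomplete methylation at the chelated 5-OH, or loss of the pivalate followed by methylation at O4' could spoil the step. The fallback separates the two oxygens and avoids carbonate. It sets out from 16 and comes back at 17. Trimethylsilyldiazomethane (MeCN–MeOH, i-Pr2NEt) methylates only the unchelated 8-OH to give 5-hydroxy-3,8-dimethoxy-2-(3-methoxy-4-pivaloyloxyphenyl)-7-(3-methylbut-2-enyloxy)chromen-4-one F11, which is no longer a hydroquinone. The chelated phenol is then methylated under Purdie conditions (MeI, Ag2O, DMF) to give 17.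

**Further compounds**
F1 | step 7 | 3-methoxy-4-pivaloyloxybenzoic anhydride | COc1cc(C(=O)OC(=O)c2ccc(OC(=O)C(C)(C)C)c(OC)c2)ccc1OC(=O)C(C)(C)C
F2 | step 7 | 2-methoxy-1-(2,4,6-trihydroxyphenyl)ethanone (purchased) | COCC(=O)c1c(O)cc(O)cc1O
F3 | step 7 | 5,7-dihydroxy-2-(4-hydroxy-3-methoxyphenyl)-3-methoxychromen-4-one | COc1cc(-c2oc3cc(O)cc(O)c3c(=O)c2OC)ccc1O
F4 | step 7 | 7-benzyloxy-2-(4-benzyloxy-3-methoxyphenyl)-5-hydroxy-3-methoxychromen-4-one | COc1cc(-c2oc3cc(OCc4ccccc4)cc(O)c3c(=O)c2OC)ccc1OCc1ccccc1
F5 | step 7 | potassium 7-benzyloxy-2-(4-benzyloxy-3-methoxyphenyl)-5-hydroxy-3-methoxy-4-oxochromen-8-yl sulfate | COc1cc(-c2oc3c(OS(=O)(=O)[O-])c(OCc4ccccc4)cc(O)c3c(=O)c2OC)ccc1OCc1ccccc1.[K+]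
F6 | step 7 | 7-benzyloxy-2-(4-benzyloxy-3-methoxyphenyl)-5,8-dihydroxy-3-methoxychromen-4-one | COc1cc(-c2oc3c(O)c(OCc4ccccc4)cc(O)c3c(=O)c2OC)ccc1OCc1ccccc1
F7 | step 7 | 7-benzyloxy-2-(4-benzyloxy-3-methoxyphenyl)-3,5,8-trimethoxychromen-4-one | COc1cc(-c2oc3c(OC)c(OCc4ccccc4)cc(OC)c3c(=O)c2OC)ccc1OCc1ccccc1
F8 | step 7 | 7-hydroxy-2-(4-hydroxy-3-methoxyphenyl)-3,5,8-trimethoxychromen-4-one | COc1cc(-c2oc3c(OC)c(O)cc(OC)c3c(=O)c2OC)ccc1O
F9 | step 6 | 4-formyl-2-methoxyphenyl pivalate | COc1cc(C=O)ccc1OC(=O)C(C)(C)C
F10 | step 6 | 1-[2,5-dimethoxy-4-(3-methylbut-2-enyloxy)phenyl]-3-hydroxy-2-methoxy-3-(3-methoxy-4-pivaloyloxyphenyl)propan-1-one (mixture of racemic diastereomers) | COc1cc(C(O)C(OC)C(=O)c2cc(OC)c(OCC=C(C)C)cc2OC)ccc1OC(=O)C(C)(C)C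
F11 | step 8 | 5-hydroxy-3,8-dimethoxy-2-(3-methoxy-4-pivaloyloxyphenyl)-7-(3-methylbut-2-enyloxy)chromen-4-one | COc1cc(-c2oc3c(OC)c(OCC=C(C)C)cc(O)c3c(=O)c2OC)ccc1OC(=O)C(C)(C)C
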